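**Retrosynthetic overview**
1. Target ⇐ global O‑debenzylation ⇐ top interflavan bond C4(top)–C8(middle), made by Lewis acid coupling of a 3‑O‑galloylated 4β‑alkoxy epicatechin with the bis‑galloylated middle–bottom dimer; each gallate ester is put on one hydroxyl at a time (electrophile, bottom unit, then the freed middle 3‑OH).
2. Key disconnection: ring C of the middle unit is opened at C4–C4a together with the interflavan bond C4–C8(bottom). C4 becomes the formyl carbon of an acyclic (2S,3R)-3-aryloxy-3-aryl-2-silyloxypropanal that already holds O1–C2 and C3–O; the partner is benzylated epicatechin 3‑O‑gallate.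
3. Enabling feature: C4 of the middle unit is a methine flanked by two phloroglucinol‑type carbons (C4a of its own ring A, ortho to the ether oxygen O1, and C8 of ring A of the bottom unit). It is therefore an aldehyde carbon after twofold Friedel–Crafts arylation, and the axial oxygen on the neighbouring C3 steers the second arylation to the 4β face.
4. The aldehyde comes from 3,4-bis(benzyloxy)benzaldehyde: Z‑cinnamate, Jacobsen cis‑epoxide (sets C2 and C3), then SN2 opening at the benzylic carbon by 3,5-bis(benzyloxy)phenol (forms O1–C2 with inversion).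
5. Ring order: rings A, B and C of the top and bottom units arrive closed in (−)-epicatechin, and all other aromatic rings arrive in the building blocks. The only ring closed in the route, and so the last, is ring C of the middle unit.

Key step: step 10

Assumption: 3,5-bis(benzyloxy)phenol, ethyl (diphenoxyphosphoryl)acetate and 3,4,5-tris(benzyloxy)benzoyl chloride are taken as catalogue compounds, and the facial sense of the Jacobsen epoxidation is assigned by analogy with unsubstituted ethyl cis‑cinnamate.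

**Step 1**
Reactants: 1 (−)-epicatechin
Product: 2 5,7,3',4'-tetra-O-benzyl-(−)-epicatechin, (2R,3R)
Conditions: BnBr (4.4 equiv), K2CO3, DMF, 0 °C → rt
Reagents that add atoms: benzyl bromide, BrCc1ccccc1
Why: Williamson ether synthesis in which carbonate deprotonates only the four phenols and not the aliphatic 3-OH, while the low temperature limits base‑induced C2 epimerization and C‑benzylation; no stereocenter is formed.

**Step 2**
Reactants: 2 5,7,3',4'-tetra-O-benzyl-(−)-epicatechin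
Product: 3 (2R,3R,4S)-5,7,3',4'-tetra-O-benzyl-4-(2-ethoxyethoxy)flavan-3-ol (4β‑alkoxy, 2,3‑cis, 3,4‑trans)
Conditions: DDQ (1.5 equiv), 2-ethoxyethanol, CH2Cl2, rt
Reagents that add atoms: 2-ethoxyethanol, CCOCCO
Why: Oxidative C4 functionalization of a benzylated flavan-3-ol, in which DDQ abstracts the benzylic hydride at C4 and the alcohol adds to the cation anti to the 3-OH, setting the 4β (4S) ether that serves as leaving group in step 13.

**Step 3**
Reactants: 3 (2R,3R,4S)-5,7,3',4'-tetra-O-benzyl-4-(2-ethoxyethoxy)flavan-3-ol; 4 3,4,5-tris(benzyloxy)benzoyl chloride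
Product: 5 (2R,3R,4S)-5,7,3',4'-tetra-O-benzyl-4-(2-ethoxyethoxy)flavan-3-yl 3,4,5-tris(benzyloxy)benzoate
Conditions: 4 (1.5 equiv), DMAP (cat.), pyridine, CH2Cl2, 0 °C → rt
Reagents that add atoms: none
Why: DMAP‑catalyzed acylation of the one free secondary hydroxyl by the acid chloride transfers a single galloyl unit, the benzylic 4‑ether being stable to these basic conditions; no stereocenter is touched.

**Step 4**
Reactants: 2 5,7,3',4'-tetra-O-benzyl-(−)-epicatechin; 4 3,4,5-tris(benzyloxy)benzoyl chloride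
Product: 6 5,7,3',4'-tetra-O-benzyl-(−)-epicatechin 3-O-[3,4,5-tris(benzyloxy)benzoate], (2R,3R)
Conditions: 4 (1.3 equiv), DMAP (cat.), pyridine, CH2Cl2, 0 °C → rt
Reagents that add atoms: none
Why: DMAP‑catalyzed acylation of the unhindered 3‑hydroxy group with the acid chloride gives the benzylated epicatechin gallate that serves as nucleophile in step 10; no stereocenter is touched.

**Step 5**
Reactants: 7 3,4-bis(benzyloxy)benzaldehyde; 8 ethyl (diphenoxyphosphoryl)acetate
Product: 9 ethyl (Z)-3-[3,4-bis(benzyloxy)phenyl]prop-2-enoate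
Conditions: NaH, THF, −78 → 0 °C
Reagents that add atoms: none
Why: Ando‑type Z‑selective Horner–Wadsworth–Emmons olefination, in which the electron‑poor diaryl phosphonate makes elimination from the kinetically formed adduct fast, so the Z‑cinnamate should predominate and the minor E isomer is removed by chromatography.

**Step 6**
Reactants: 9 ethyl (Z)-3-[3,4-bis(benzyloxy)phenyl]prop-2-enoate
Product: 10 ethyl (2S,3S)-3-[3,4-bis(benzyloxy)phenyl]oxirane-2-carboxylate (cis‑glycidate)
Conditions: (S,S)-N,N'-bis(3,5-di-tert-butylsalicylidene)-1,2-cyclohexanediaminomanganese chloride (trivalent manganese, 6 mol %), 4-phenylpyridine N-oxide (0.25 equiv), aq NaOCl (pH 11.3), CH2Cl2, 4 °C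
Reagents that add atoms: sodium hypochlorite, [Na+].[O-]Cl
Why: Jacobsen epoxidation, for which cis‑cinnamate esters are among the best substrates; the chiral oxo‑manganese species delivers oxygen to one face of the Z‑alkene and sets both epoxide carbons (2S,3S) with the (S,S) catalyst.

**Step 7**
Reactants: 10 ethyl (2S,3S)-3-[3,4-bis(benzyloxy)phenyl]oxirane-2-carboxylate; 11 3,5-bis(benzyloxy)phenol
Product: 12 ethyl (2S,3R)-3-[3,5-bis(benzyloxy)phenoxy]-3-[3,4-bis(benzyloxy)phenyl]-2-hydroxypropanoate (threo)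
Conditions: 11 (1.2 equiv), Cs2CO3 (0.3 equiv), DMF, 60 °C
Reagents that add atoms: none
Why: Base‑mediated SN2 opening of a 3‑arylglycidate by a phenoxide at the benzylic carbon, the usual site of attack in this substrate class, forms the O1–C2 ether bond with inversion and turns the cis‑epoxide into the threo (2S,3R) ether‑alcohol that maps onto the 2,3‑cis flavan, while the ester‑bearing carbon is untouched.

**Step 8**
Reactants: 12 ethyl (2S,3R)-3-[3,5-bis(benzyloxy)phenoxy]-3-[3,4-bis(benzyloxy)phenyl]-2-hydroxypropanoate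
Product: 13 ethyl (2S,3R)-3-[3,5-bis(benzyloxy)phenoxy]-3-[3,4-bis(benzyloxy)phenyl]-2-[(tert-butyldimethylsilyl)oxy]propanoate
Conditions: TBSOTf, 2,6-lutidine, CH2Cl2, 0 °C
Reagents that add atoms: tert-butyldimethylsilyl triflate, CC(C)(C)[Si](C)(C)OS(=O)(=O)C(F)(F)F
Why: Silyl ether formation on the hindered secondary alcohol with the silyl triflate; the group survives iBu2AlH and TMSOTf and is removed by fluoride in step 11.

**Step 9**
Reactants: 13 ethyl (2S,3R)-3-[3,5-bis(benzyloxy)phenoxy]-3-[3,4-bis(benzyloxy)phenyl]-2-[(tert-butyldimethylsilyl)oxy]propanoate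
Product: 14 (2S,3R)-3-[3,5-bis(benzyloxy)phenoxy]-3-[3,4-bis(benzyloxy)phenyl]-2-[(tert-butyldimethylsilyl)oxy]propanal
Conditions: iBu2AlH (1.1 equiv), CH2Cl2, −78 °C; MeOH, then aq potassium sodium tartrate
Reagents that add atoms: none
Why: Partial reduction of an α‑silyloxy ester at −78 °C stops at the tetrahedral aluminium hemiacetal, which collapses to the aldehyde only on work‑up, and the neutral tartrate work‑up avoids α‑epimerization and β‑elimination of the aryloxide.

**Step 10**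
Reactants: 14 (2S,3R)-3-[3,5-bis(benzyloxy)phenoxy]-3-[3,4-bis(benzyloxy)phenyl]-2-[(tert-butyldimethylsilyl)oxy]propanal; 6 5,7,3',4'-tetra-O-benzyl-(−)-epicatechin 3-O-[3,4,5-tris(benzyloxy)benzoate]
Product: 17 octa-O-benzyl procyanidin B2 upper-unit 3-O-TBS ether lower-unit 3-O-[3,4,5-tris(benzyloxy)benzoate], via flavan-4-ol 15 (not isolated), via flavan-4-yl cation 16 (not isolated)
Conditions: 6 (3 equiv), TMSOTf (0.3 equiv), 4 Å MS, CH2Cl2, −78 → −40 °C, slow addition of 14; Et3N quench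
Reagents that add atoms: none
Why: Proposed new method: TMSOTf activates the aldehyde of 14 for intramolecular Friedel–Crafts hydroxyalkylation at an ortho carbon of the 3,5-bis(benzyloxy)phenoxy ring (6‑exo‑trig closure of ring C through the C4–C4a bond, the two ortho positions being equivalent), and the resulting flavan-4-ol 15 ionizes under the same acid to the ring‑A‑stabilized cation 16, which is captured by C8 of 6. The closest known reaction types are the acid‑mediated cyclization of 3‑aryloxypropanals to chroman-4-ols, the bisarylation of aldehydes by electron‑rich arenes, and the Lewis acid coupling of 4‑oxygenated flavan-3-ol ethers with flavan nucleophiles. C2 and C3 are carried over unchanged from 14, and the new C4 center is set in the last bond formation, where the half‑chair cation with equatorial 2‑aryl and axial 3‑silyloxy groups is attacked anti to the 3‑oxygen as in the 4β‑selective couplings of the epicatechin series, so both C4 epimers of 15 converge on one product. The step needs ring closure to precede intermolecular attack on the aldehyde (secured by the six‑membered transition state and the phloroglucinol‑type nucleophilicity of the tethered ring), C8 over C6 selectivity in 6 (the usual preference of benzylated flavans, the ester‑deactivated galloyl ring staying inert), and capture of 16 by 6 instead of by product (excess 6 and slow addition of 14).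

**Step 11**
Reactants: 17 octa-O-benzyl procyanidin B2 upper-unit 3-O-TBS ether lower-unit 3-O-[3,4,5-tris(benzyloxy)benzoate]
Product: 18 octa-O-benzyl procyanidin B2 lower-unit 3-O-[3,4,5-tris(benzyloxy)benzoate] (upper 3-OH free)
Conditions: Bu4NF, AcOH (1:1), THF, rt → 40 °C
Reagents that add atoms: none
Why: Fluoride‑mediated cleavage of the Si–O bond, buffered with acetic acid so that the gallate ester of the lower unit is not attacked by basic fluoride or alkoxide; no stereocenter is touched.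

**Step 12**
Reactants: 18 octa-O-benzyl procyanidin B2 lower-unit 3-O-[3,4,5-tris(benzyloxy)benzoate]; 4 3,4,5-tris(benzyloxy)benzoyl chloride
Product: 19 octa-O-benzyl procyanidin B2 bis[3,4,5-tris(benzyloxy)benzoate] (esters on the 3‑oxygens of both units)
Conditions: 4 (3 equiv), DMAP (1 equiv), pyridine, CH2Cl2, rt → 40 °C
Reagents that add atoms: none
Why: DMAP‑catalyzed acylation of the single free secondary hydroxyl, which sits next to the C4 aryl group and therefore needs excess acid chloride and gentle warming, transfers one galloyl unit; no stereocenter is affected.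

**Step 13**
Reactants: 19 octa-O-benzyl procyanidin B2 bis[3,4,5-tris(benzyloxy)benzoate]; 5 (2R,3R,4S)-5,7,3',4'-tetra-O-benzyl-4-(2-ethoxyethoxy)flavan-3-yl 3,4,5-tris(benzyloxy)benzoate
Product: 20 dodeca-O-benzyl procyanidin C1 tris[3,4,5-tris(benzyloxy)benzoate] (three benzylated epicatechin units joined (4β→8) twice, each 3‑oxygen esterified)
Conditions: 19 (1.5 equiv), TMSOTf (0.5 equiv), CH2Cl2, −78 → −20 °C; Et3N quench
Reagents that add atoms: none
Why: Lewis acid‑mediated Friedel–Crafts interflavan coupling of a 3‑O‑acyl‑4‑alkoxyflavan with a benzylated flavan nucleophile, in which ionization at C4 of 5 is followed by attack of C8 of the upper unit of 19 (its most accessible electron‑rich free position) anti to the 3‑acyloxy group, whose neighbouring‑group participation on the α face reinforces the 4β→8 outcome, with 19 in excess to suppress self‑condensation of 5.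

**Step 14**
Reactants: 20 dodeca-O-benzyl procyanidin C1 tris[3,4,5-tris(benzyloxy)benzoate]
Product: 21 procyanidin C1 3,3',3''-tri-O-gallate
Conditions: H2 (1 atm), Pd(OH)2/C, THF/MeOH/H2O, rt; filtration and lyophilization
Reagents that add atoms: none
Why: Catalytic hydrogenolysis should cleave all 21 benzyl ethers, while the aryl esters, the interflavan bonds and the benzylic O1–C2 bonds of the flavan rings are known to survive Pd(OH)2/C under neutral conditions.

**Compound list**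
1 | (−)-epicatechin | O[C@@H]1Cc2c(O)cc(O)cc2O[C@@H]1c1ccc(O)c(O)c1 | starting material
2 | 5,7,3',4'-tetra-O-benzyl-(−)-epicatechin | O[C@@H]1Cc2c(OCc3ccccc3)cc(OCc3ccccc3)cc2O[C@@H]1c1ccc(OCc2ccccc2)c(OCc2ccccc2)c1 | intermediate
3 | (2R,3R,4S)-5,7,3',4'-tetra-O-benzyl-4-(2-ethoxyethoxy)flavan-3-ol | CCOCCO[C@H]1c2c(OCc3ccccc3)cc(OCc3ccccc3)cc2O[C@H](c2ccc(OCc3ccccc3)c(OCc3ccccc3)c2)[C@@H]1O | intermediate
4 | 3,4,5-tris(benzyloxy)benzoyl chloride | O=C(Cl)c1cc(OCc2ccccc2)c(OCc2ccccc2)c(OCc2ccccc2)c1 | starting material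
5 | (2R,3R,4S)-5,7,3',4'-tetra-O-benzyl-4-(2-ethoxyethoxy)flavan-3-yl 3,4,5-tris(benzyloxy)benzoate | CCOCCO[C@H]1c2c(OCc3ccccc3)cc(OCc3ccccc3)cc2O[C@H](c2ccc(OCc3ccccc3)c(OCc3ccccc3)c2)[C@@H]1OC(=O)c1cc(OCc2ccccc2)c(OCc2ccccc2)c(OCc2ccccc2)c1 | intermediate
6 | 5,7,3',4'-tetra-O-benzyl-(−)-epicatechin 3-O-[3,4,5-tris(benzyloxy)benzoate] | O=C(O[C@@H]1Cc2c(OCc3ccccc3)cc(OCc3ccccc3)cc2O[C@@H]1c1ccc(OCc2ccccc2)c(OCc2ccccc2)c1)c1cc(OCc2ccccc2)c(OCc2ccccc2)c(OCc2ccccc2)c1 | intermediate
7 | 3,4-bis(benzyloxy)benzaldehyde | O=Cc1ccc(OCc2ccccc2)c(OCc2ccccc2)c1 | starting material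
8 | ethyl (diphenoxyphosphoryl)acetate | CCOC(=O)CP(=O)(Oc1ccccc1)Oc1ccccc1 | starting material
9 | ethyl (Z)-3-[3,4-bis(benzyloxy)phenyl]prop-2-enoate | CCOC(=O)/C=C\c1ccc(OCc2ccccc2)c(OCc2ccccc2)c1 | intermediate
10 | ethyl (2S,3S)-3-[3,4-bis(benzyloxy)phenyl]oxirane-2-carboxylate (cis) | CCOC(=O)[C@H]1O[C@H]1c1ccc(OCc2ccccc2)c(OCc2ccccc2)c1 | intermediate
11 | 3,5-bis(benzyloxy)phenol | Oc1cc(OCc2ccccc2)cc(OCc2ccccc2)c1 | starting material
12 | ethyl (2S,3R)-3-[3,5-bis(benzyloxy)phenoxy]-3-[3,4-bis(benzyloxy)phenyl]-2-hydroxypropanoate | CCOC(=O)[C@@H](O)[C@H](Oc1cc(OCc2ccccc2)cc(OCc2ccccc2)c1)c1ccc(OCc2ccccc2)c(OCc2ccccc2)c1 | intermediate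
13 | ethyl (2S,3R)-3-[3,5-bis(benzyloxy)phenoxy]-3-[3,4-bis(benzyloxy)phenyl]-2-[(tert-butyldimethylsilyl)oxy]propanoate | CCOC(=O)[C@@H](O[Si](C)(C)C(C)(C)C)[C@H](Oc1cc(OCc2ccccc2)cc(OCc2ccccc2)c1)c1ccc(OCc2ccccc2)c(OCc2ccccc2)c1 | intermediate
14 | (2S,3R)-3-[3,5-bis(benzyloxy)phenoxy]-3-[3,4-bis(benzyloxy)phenyl]-2-[(tert-butyldimethylsilyl)oxy]propanal | O=C[C@@H](O[Si](C)(C)C(C)(C)C)[C@H](Oc1cc(OCc2ccccc2)cc(OCc2ccccc2)c1)c1ccc(OCc2ccccc2)c(OCc2ccccc2)c1 | intermediate
15 | (2R,3R)-5,7,3',4'-tetra-O-benzyl-3-O-TBS-2,3-cis-flavan-3,4-diol, both C4 epimers | CC(C)(C)[Si](C)(C)O[C@@H]1C(O)c2c(OCc3ccccc3)cc(OCc3ccccc3)cc2O[C@@H]1c1ccc(OCc2ccccc2)c(OCc2ccccc2)c1 | intermediate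
16 | (2R,3R)-5,7,3',4'-tetra-O-benzyl-3-O-TBS-2,3-cis-flavan-4-yl cation | CC(C)(C)[Si](C)(C)O[C@@H]1[CH+]c2c(OCc3ccccc3)cc(OCc3ccccc3)cc2O[C@@H]1c1ccc(OCc2ccccc2)c(OCc2ccccc2)c1 | intermediate
17 | octa-O-benzyl procyanidin B2, upper-unit 3-O-TBS ether, lower-unit 3-O-[3,4,5-tris(benzyloxy)benzoate] | CC(C)(C)[Si](C)(C)O[C@@H]1[C@@H](c2c(OCc3ccccc3)cc(OCc3ccccc3)c3c2O[C@H](c2ccc(OCc4ccccc4)c(OCc4ccccc4)c2)[C@H](OC(=O)c2cc(OCc4ccccc4)c(OCc4ccccc4)c(OCc4ccccc4)c2)C3)c2c(OCc3ccccc3)cc(OCc3ccccc3)cc2O[C@@H]1c1ccc(OCc2ccccc2)c(OCc2ccccc2)c1 | intermediate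
18 | octa-O-benzyl procyanidin B2, lower-unit 3-O-[3,4,5-tris(benzyloxy)benzoate], upper 3-OH free | O[C@@H]1[C@@H](c2c(OCc3ccccc3)cc(OCc3ccccc3)c3c2O[C@H](c2ccc(OCc4ccccc4)c(OCc4ccccc4)c2)[C@H](OC(=O)c2cc(OCc4ccccc4)c(OCc4ccccc4)c(OCc4ccccc4)c2)C3)c2c(OCc3ccccc3)cc(OCc3ccccc3)cc2O[C@@H]1c1ccc(OCc2ccccc2)c(OCc2ccccc2)c1 | intermediate
19 | octa-O-benzyl procyanidin B2 bis[3,4,5-tris(benzyloxy)benzoate] | O=C(O[C@@H]1[C@@H](c2c(OCc3ccccc3)cc(OCc3ccccc3)c3c2O[C@H](c2ccc(OCc4ccccc4)c(OCc4ccccc4)c2)[C@H](OC(=O)c2cc(OCc4ccccc4)c(OCc4ccccc4)c(OCc4ccccc4)c2)C3)c2c(OCc3ccccc3)cc(OCc3ccccc3)cc2O[C@@H]1c1ccc(OCc2ccccc2)c(OCc2ccccc2)c1)c1cc(OCc2ccccc2)c(OCc2ccccc2)c(OCc2ccccc2)c1 | intermediate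
20 | dodeca-O-benzyl procyanidin C1 tris[3,4,5-tris(benzyloxy)benzoate] | O=C(O[C@@H]1[C@@H](c2c(OCc3ccccc3)cc(OCc3ccccc3)c3c2O[C@H](c2ccc(OCc4ccccc4)c(OCc4ccccc4)c2)[C@H](OC(=O)c2cc(OCc4ccccc4)c(OCc4ccccc4)c(OCc4ccccc4)c2)C3)c2c(OCc3ccccc3)cc(OCc3ccccc3)c([C@H]3c4c(OCc5ccccc5)cc(OCc5ccccc5)cc4O[C@H](c4ccc(OCc5ccccc5)c(OCc5ccccc5)c4)[C@@H]3OC(=O)c3cc(OCc4ccccc4)c(OCc4ccccc4)c(OCc4ccccc4)c3)c2O[C@@H]1c1ccc(OCc2ccccc2)c(OCc2ccccc2)c1)c1cc(OCc2ccccc2)c(OCc2ccccc2)c(OCc2ccccc2)c1 | intermediate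
21 | procyanidin C1 3,3',3''-tri-O-gallate | O=C(O[C@@H]1[C@@H](c2c(O)cc(O)c3c2O[C@H](c2ccc(O)c(O)c2)[C@H](OC(=O)c2cc(O)c(O)c(O)c2)C3)c2c(O)cc(O)c([C@H]3c4c(O)cc(O)cc4O[C@H](c4ccc(O)c(O)c4)[C@@H]3OC(=O)c3cc(O)c(O)c(O)c3)c2O[C@@H]1c1ccc(O)c(O)c1)c1cc(O)c(O)c(O)c1 | target

**Step count and risks**
Total steps: 14. Longest linear sequence: 10 steps (7 → 21, steps 5 to 14).

Steps most likely to fail:

1. Step 10 (proposed new method). Intermolecular arylation of the aldehyde could outrun the ring closure, which would lose the cyclic control of C4, or cation 16 could be captured by product instead of by 6, which would give oligomers. Fallback: the two events are separated with known reactions. Setting out from 14, acid‑mediated cyclization in the presence of 2-ethoxyethanol (camphorsulfonic acid cat., 2-ethoxyethanol/CH2Cl2, 0 °C; the known closure of 3‑aryloxypropanals and their acetals to 4‑alkoxychromans) should give the isolable (2R,3R)-5,7,3',4'-tetra-O-benzyl-3-O-TBS-4-(2-ethoxyethoxy)-2,3-cis-flavan F1 as a C4 epimer mixture. F1 is then used as a conventional 4‑alkoxy electrophile with 6 (TMSOTf cat., CH2Cl2, −78 °C), which comes back to the route at 17.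

2. Step 7. The phenoxide could attack the ester‑bearing carbon, the electron‑rich benzylic center could partly ionize and open without clean inversion, or base could epimerize or eliminate the β‑aryloxy ester. Fallback: the ester is taken out of play before the ether bond is made. Setting out from 10, NaBH4 (EtOH, 0 °C) should give the cis‑epoxy alcohol [(2R,3S)-3-[3,4-bis(benzyloxy)phenyl]oxiran-2-yl]methanol F2. Phenoxide opening at the benzylic carbon with inversion (11, NaOH, aqueous dioxane, 70 °C; the known C3‑selective opening of 3‑arylglycidols) should give the (2R,3R)-3-aryloxy-1,2-diol F3. Double silylation (TBSOTf, 2,6-lutidine) gives the bis‑silyl ether F4, selective cleavage of the primary silyl ether (HF·pyridine, THF/pyridine, 0 °C) gives the primary alcohol F5, and Dess–Martin oxidation comes back to the route at 14.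

3. Step 13. The 3‑O‑acyl group could slow ionization at C4 of the electrophile, so that coupling with the bulky bis‑gallate dimer stalls or loses its C8 regioselectivity while the electrophile self‑condenses. Fallback: the more reactive non‑acylated electrophile is used and the last ester is made afterwards. Setting out from 19 and 3, TMSOTf‑mediated coupling (19 in excess, CH2Cl2, −78 °C; the standard 4β‑selective coupling of a 4‑alkoxyflavan-3-ol) should give dodeca-O-benzyl procyanidin C1 bis[3,4,5-tris(benzyloxy)benzoate] with the top 3-OH free F6. Acylation of this one hydroxyl with 4 (DMAP, pyridine, CH2Cl2, rt → 40 °C) comes back to the route at 20.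

**Further compounds**
F1 | step 10 | (2R,3R)-5,7,3',4'-tetra-O-benzyl-3-O-(tert-butyldimethylsilyl)-4-(2-ethoxyethoxy)-2,3-cis-flavan, C4 epimers | CCOCCOC1c2c(OCc3ccccc3)cc(OCc3ccccc3)cc2O[C@H](c2ccc(OCc3ccccc3)c(OCc3ccccc3)c2)[C@@H]1O[Si](C)(C)C(C)(C)C
F2 | step 7 | [(2R,3S)-3-[3,4-bis(benzyloxy)phenyl]oxiran-2-yl]methanol (cis) | OC[C@H]1O[C@H]1c1ccc(OCc2ccccc2)c(OCc2ccccc2)c1
F3 | step 7 | (2R,3R)-3-[3,5-bis(benzyloxy)phenoxy]-3-[3,4-bis(benzyloxy)phenyl]propane-1,2-diol | OC[C@@H](O)[C@H](Oc1cc(OCc2ccccc2)cc(OCc2ccccc2)c1)c1ccc(OCc2ccccc2)c(OCc2ccccc2)c1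
F4 | step 7 | (2R,3R)-3-[3,5-bis(benzyloxy)phenoxy]-3-[3,4-bis(benzyloxy)phenyl]-1,2-bis[(tert-butyldimethylsilyl)oxy]propane | CC(C)(C)[Si](C)(C)OC[C@@H](O[Si](C)(C)C(C)(C)C)[C@H](Oc1cc(OCc2ccccc2)cc(OCc2ccccc2)c1)c1ccc(OCc2ccccc2)c(OCc2ccccc2)c1
F5 | step 7 | (2R,3R)-3-[3,5-bis(benzyloxy)phenoxy]-3-[3,4-bis(benzyloxy)phenyl]-2-[(tert-butyldimethylsilyl)oxy]propan-1-ol | OC[C@@H](O[Si](C)(C)C(C)(C)C)[C@H](Oc1cc(OCc2ccccc2)cc(OCc2ccccc2)c1)c1ccc(OCc2ccccc2)c(OCc2ccccc2)c1
F6 | step 13 | dodeca-O-benzyl procyanidin C1 bis[3,4,5-tris(benzyloxy)benzoate] (esters on the middle and bottom units, top 3-OH free) | O=C(O[C@@H]1[C@@H](c2c(OCc3ccccc3)cc(OCc3ccccc3)c3c2O[C@H](c2ccc(OCc4ccccc4)c(OCc4ccccc4)c2)[C@H](OC(=O)c2cc(OCc4ccccc4)c(OCc4ccccc4)c(OCc4ccccc4)c2)C3)c2c(OCc3ccccc3)cc(OCc3ccccc3)c([C@H]3c4c(OCc5ccccc5)cc(OCc5ccccc5)cc4O[C@H](c4ccc(OCc5ccccc5)c(OCc5ccccc5)c4)[C@@H]3O)c2O[C@@H]1c1ccc(OCc2ccccc2)c(OCc2ccccc2)c1)c1cc(OCc2ccccc2)c(OCc2ccccc2)c(OCc2ccccc2)c1
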